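## Retrosynthetic overview

1. The target comes from a silyl-protected macrocyclic hydroxy lactone by C6–O angeloylation and C9–O desilylation.
2. Key disconnection, C6–C7: a 3-(bromomethyl)butenolide is reduced by CrCl2 to an allylchromium whose nucleophilic terminus is C7, the β-carbon of the lactone (a lactone homoenolate equivalent). It attacks the C6 epoxy aldehyde, closes the ten-membered ring and sets C6 and C7.
3. The bromomethyl butenolide comes from ring-closing metathesis of a 2-(bromomethyl)acrylate of a C8 vinyl carbinol; the C4–C5 epoxide comes from a Sharpless epoxidation.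
4. C8/C9 come from an iridium-catalysed anti-(benzoyloxy)allylation of a C9 alcohol; C10 comes from a Ru–BINAP hydrogenation of 8-hydroxygeranyl acetate (C1–C6, C9, C10, C14, C15 all from geranyl acetate).
5. Ring order: epoxide, then butenolide, then the ten-membered carbocycle last.

Locants are germacrane locants: ring C1–C10 (C15 on C4, C14 on C10), epoxide C4–C5, O-angelate on C6, lactone C7–C11(=C13H2)–C12(=O)–O–C8, OH on C9. The target is (4R,5R,6R,7S,8S,9R,10R).

Assumption: the absolute sense of the Ir–SEGPHOS allylation (step 4) is assigned by analogy with simple alcohol allylations; if it runs the other way, the mirror-image ligand is used. The Ru–BINAP hydrogenation (step 2) uses the enantiomer of BINAP that gives the drawn C10 configuration.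

## Route

Step 1
Reactants: 1 geranyl acetate [(2E)-3,7-dimethylocta-2,6-dien-1-yl acetate]
Product: 2 (2E,6E)-8-hydroxy-3,7-dimethylocta-2,6-dien-1-yl acetate
Conditions: SeO2 (10 mol %), t-BuOOH (2 equiv), salicylic acid (10 mol %), CH2Cl2, rt
Reagents that add atoms: tert-butyl hydroperoxide, CC(C)(C)OO
Why: Sharpless–Umbreit allylic oxidation (ene reaction then 2,3-shift) attacks the (E)-methyl group of the electron-richer distal alkene and leaves the allylic acetate alkene alone.

Step 2
Reactants: 2 (2E,6E)-8-hydroxy-3,7-dimethylocta-2,6-dien-1-yl acetate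
Product: 3 (2E,7R)-8-hydroxy-3,7-dimethyloct-2-en-1-yl acetate
Conditions: Ru(OAc)2(BINAP) (1 mol %, catalyst enantiomer chosen for the required face), H2 (50 atm), MeOH, 25 °C
Reagents that add atoms: none
Why: Noyori hydroxyl-directed asymmetric hydrogenation reduces only the alkene next to the free CH2OH and sets C10 (R) by ligand-controlled delivery of H2 to one face.

Step 3
Reactants: 4 acrolein; 5 benzoic anhydride
Product: 6 prop-2-ene-1,1-diyl dibenzoate
Conditions: H2SO4 (cat.), CH2Cl2, 0 °C → rt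
Reagents that add atoms: none
Why: acid-catalysed acylal formation (1,1-diacylation of an aldehyde by an anhydride) gives the allyl donor for step 4.

Step 4
Reactants: 3 (2E,7R)-8-hydroxy-3,7-dimethyloct-2-en-1-yl acetate; 6 prop-2-ene-1,1-diyl dibenzoate
Product: 8 (3S,4R,5R,9E)-11-acetoxy-4-hydroxy-5,9-dimethylundeca-1,9-dien-3-yl benzoate, via aldehyde 7 (not isolated)
Conditions: [Ir(cod)Cl]2 (2.5 mol %), (S)-SEGPHOS (5 mol %), 4-cyano-3-nitrobenzoic acid (10 mol %), K3PO4 (20 mol %), THF, 60 °C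
Reagents that add atoms: none
Why: Krische transfer-hydrogenative anti-(α-benzoyloxy)allylation: the alcohol is dehydrogenated to 7, which reacts through a closed chair with the (benzoyloxy)allyliridium to give the anti C8–O/C9–O pair, the ligand (not the C10 methyl) fixing the aldehyde face (C8 S, C9 R).

Step 5
Reactants: 8 (3S,4R,5R,9E)-11-acetoxy-4-hydroxy-5,9-dimethylundeca-1,9-dien-3-yl benzoate
Product: 9 (3S,4R,5R,9E)-11-acetoxy-5,9-dimethyl-4-(triethylsilyloxy)undeca-1,9-dien-3-yl benzoate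
Conditions: Et3SiOTf, 2,6-lutidine, CH2Cl2, −78 °C
Reagents that add atoms: triethylsilyl trifluoromethanesulfonate, CC[Si](CC)(CC)OS(=O)(=O)C(F)(F)F
Why: silyl ether formation on the only free hydroxyl keeps C9–O distinct from C8–O (lactone) and C6–O (angelate) for the rest of the route.

Step 6
Reactants: 9 (3S,4R,5R,9E)-11-acetoxy-5,9-dimethyl-4-(triethylsilyloxy)undeca-1,9-dien-3-yl benzoate
Product: 10 (2E,7R,8R,9S)-3,7-dimethyl-8-(triethylsilyloxy)undeca-2,10-diene-1,9-diol
Conditions: i-Bu2AlH (5 equiv), CH2Cl2, −78 °C; Rochelle salt work-up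
Reagents that add atoms: none
Why: reductive cleavage of both esters at low temperature frees C8–OH and C6–OH without the basic conditions that would let the silyl group migrate from O9 to O8.

Step 7
Reactants: 10 (2E,7R,8R,9S)-3,7-dimethyl-8-(triethylsilyloxy)undeca-2,10-diene-1,9-diol
Product: 11 (3S,4R,5R)-8-[(2R,3R)-3-(hydroxymethyl)-2-methyloxiran-2-yl]-5-methyl-4-(triethylsilyloxy)oct-1-en-3-ol
Conditions: Ti(OiPr)4 (10 mol %), D-(−)-diethyl tartrate (12 mol %), t-BuOOH (1.5 equiv), 4 Å MS, CH2Cl2, −20 °C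
Reagents that add atoms: tert-butyl hydroperoxide, CC(C)(C)OO
Why: Katsuki–Sharpless asymmetric epoxidation: the D-tartrate catalyst epoxidises the primary trisubstituted allylic alcohol with reagent control to the (4R,5R) epoxide (the (2R,3R)-epoxygeraniol sense), while the vinyl carbinol reacts orders of magnitude more slowly.

Step 8
Reactants: 11 (3S,4R,5R)-8-[(2R,3R)-3-(hydroxymethyl)-2-methyloxiran-2-yl]-5-methyl-4-(triethylsilyloxy)oct-1-en-3-ol
Product: 12 (2S,3R)-3-[(4R,5R,6S)-6-hydroxy-4-methyl-5-(triethylsilyloxy)oct-7-en-1-yl]-3-methyloxirane-2-carbaldehyde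
Conditions: TEMPO (10 mol %), PhI(OAc)2 (1.1 equiv), CH2Cl2, 0 °C → rt
Reagents that add atoms: none
Why: oxoammonium (TEMPO) oxidation is selective for the primary alcohol over the hindered secondary one and does not touch the epoxide (the C5 label changes to S only because CHO outranks C4).

Step 9
Reactants: 12 (2S,3R)-3-[(4R,5R,6S)-6-hydroxy-4-methyl-5-(triethylsilyloxy)oct-7-en-1-yl]-3-methyloxirane-2-carbaldehyde; 13 2-(bromomethyl)prop-2-enoic acid
Product: 14 (3S,4R,5R)-8-[(2R,3S)-3-formyl-2-methyloxiran-2-yl]-5-methyl-4-(triethylsilyloxy)oct-1-en-3-yl 2-(bromomethyl)prop-2-enoate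
Conditions: DCC, DMAP (5 mol %), CH2Cl2, −20 → 0 °C
Reagents that add atoms: none
Why: Steglich esterification of the only free hydroxyl (C8–OH) places the lactone oxygen correctly; DMAP is kept low and cold to avoid quaternisation by the allylic bromide.

Step 10
Reactants: 14 (3S,4R,5R)-8-[(2R,3S)-3-formyl-2-methyloxiran-2-yl]-5-methyl-4-(triethylsilyloxy)oct-1-en-3-yl 2-(bromomethyl)prop-2-enoate
Product: 15 (2S,3R)-3-{(4R,5R)-5-[(2S)-4-(bromomethyl)-5-oxo-2,5-dihydrofuran-2-yl]-4-methyl-5-(triethylsilyloxy)pentyl}-3-methyloxirane-2-carbaldehyde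
Conditions: second-generation Hoveyda–Grubbs catalyst (10 mol %), toluene, 80 °C, 0.01 M
Reagents that add atoms: none
Why: ring-closing metathesis of an allyl 2-substituted acrylate (as for α-methyl butenolides) forms the five-membered lactone with loss of ethylene and touches no stereocentre.

Step 11
Reactants: 15 (2S,3R)-3-{(4R,5R)-5-[(2S)-4-(bromomethyl)-5-oxo-2,5-dihydrofuran-2-yl]-4-methyl-5-(triethylsilyloxy)pentyl}-3-methyloxirane-2-carbaldehyde
Product: 17 (4R,5R,6R,7R,8S,9R,10R)-4,5-epoxy-6-hydroxy-9-(triethylsilyloxy)germacr-11(13)-en-12,8-olide, via allylchromium dichloride 16 (not isolated)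
Conditions: CrCl2 (8 equiv), THF, rt, syringe-pump addition of 15 (final 2 mM)
Reagents that add atoms: none
Why: Proposed new method: a ten-membered-ring, intramolecular variant of the known CrCl2 Nozaki–Hiyama allylation of aldehydes with 3-(bromomethyl)butenolides, in which CrCl2 makes the allylchromium 16 whose γ-terminus C7 (the lactone β-carbon, a homoenolate equivalent) adds to the C6 aldehyde through a chair; the ring-locked (E)-type allyl unit with C5 equatorial gives the anti C6/C7 array, the tether can only span to the butenolide face opposite C9 (trans C7/C8), and the epoxide C–O lies anti to the forming bond (Felkin–Anh), so all three preferences converge on the target configuration (C7 is labelled R here only because of CIP priorities).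

Step 12
Reactants: 17 (4R,5R,6R,7R,8S,9R,10R)-4,5-epoxy-6-hydroxy-9-(triethylsilyloxy)germacr-11(13)-en-12,8-olide; 18 angelic acid [(2Z)-2-methylbut-2-enoic acid]
Product: 19 (4R,5R,6R,7R,8S,9R,10R)-6-angeloyloxy-4,5-epoxy-9-(triethylsilyloxy)germacr-11(13)-en-12,8-olide
Conditions: 2,4,6-trichlorobenzoyl chloride, Et3N, toluene, rt; then 17, 75 °C
Reagents that add atoms: none
Why: Yamaguchi-type acylation through the mixed anhydride, run without DMAP, esterifies the hindered C6–OH without Z→E isomerisation to the tiglate and without forming an alkoxide that could translactonise.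

Step 13
Reactants: 19 (4R,5R,6R,7R,8S,9R,10R)-6-angeloyloxy-4,5-epoxy-9-(triethylsilyloxy)germacr-11(13)-en-12,8-olide
Product: 20 CNP0165329.1, (4R,5R,6R,7S,8S,9R,10R)-6-angeloyloxy-4,5-epoxy-9-hydroxygermacr-11(13)-en-12,8-olide
Conditions: HF·pyridine, pyridine, THF, 0 °C
Reagents that add atoms: none
Why: buffered fluoride cleavage of the triethylsilyl ether is mild enough for the epoxide, angelate and α-methylene lactone; no stereocentre changes (C7 becomes S by CIP priority only).

## Compound list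

1 | geranyl acetate, (2E)-3,7-dimethylocta-2,6-dien-1-yl acetate | CC(C)=CCC/C(C)=C/COC(C)=O | starting material
2 | (2E,6E)-8-hydroxy-3,7-dimethylocta-2,6-dien-1-yl acetate | OC/C(C)=C/CC/C(C)=C/COC(C)=O | intermediate
3 | (2E,7R)-8-hydroxy-3,7-dimethyloct-2-en-1-yl acetate | OC[C@H](C)CCC/C(C)=C/COC(C)=O | intermediate
4 | acrolein (prop-2-enal) | C=CC=O | starting material
5 | benzoic anhydride | O=C(OC(=O)c1ccccc1)c1ccccc1 | starting material
6 | prop-2-ene-1,1-diyl dibenzoate | C=CC(OC(=O)c1ccccc1)OC(=O)c1ccccc1 | intermediate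
7 | (2E,7R)-3,7-dimethyl-8-oxooct-2-en-1-yl acetate (aldehyde, not isolated) | O=C[C@H](C)CCC/C(C)=C/COC(C)=O | intermediate
8 | (3S,4R,5R,9E)-11-acetoxy-4-hydroxy-5,9-dimethylundeca-1,9-dien-3-yl benzoate | O=C(c1ccccc1)O[C@@H](C=C)[C@H](O)[C@H](C)CCC/C(C)=C/COC(C)=O | intermediate
9 | (3S,4R,5R,9E)-11-acetoxy-5,9-dimethyl-4-(triethylsilyloxy)undeca-1,9-dien-3-yl benzoate | O=C(c1ccccc1)O[C@@H](C=C)[C@H](O[Si](CC)(CC)CC)[C@H](C)CCC/C(C)=C/COC(C)=O | intermediate
10 | (2E,7R,8R,9S)-3,7-dimethyl-8-(triethylsilyloxy)undeca-2,10-diene-1,9-diol | O[C@@H](C=C)[C@H](O[Si](CC)(CC)CC)[C@H](C)CCC/C(C)=C/CO | intermediate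
11 | (3S,4R,5R)-8-[(2R,3R)-3-(hydroxymethyl)-2-methyloxiran-2-yl]-5-methyl-4-(triethylsilyloxy)oct-1-en-3-ol | O[C@@H](C=C)[C@H](O[Si](CC)(CC)CC)[C@H](C)CCC[C@@]1(C)O[C@@H]1CO | intermediate
12 | (2S,3R)-3-[(4R,5R,6S)-6-hydroxy-4-methyl-5-(triethylsilyloxy)oct-7-en-1-yl]-3-methyloxirane-2-carbaldehyde | O[C@@H](C=C)[C@H](O[Si](CC)(CC)CC)[C@H](C)CCC[C@@]1(C)O[C@@H]1C=O | intermediate
13 | 2-(bromomethyl)prop-2-enoic acid | C=C(CBr)C(=O)O | starting material
14 | (3S,4R,5R)-8-[(2R,3S)-3-formyl-2-methyloxiran-2-yl]-5-methyl-4-(triethylsilyloxy)oct-1-en-3-yl 2-(bromomethyl)prop-2-enoate | C=C(CBr)C(=O)O[C@@H](C=C)[C@H](O[Si](CC)(CC)CC)[C@H](C)CCC[C@@]1(C)O[C@@H]1C=O | intermediate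
15 | (2S,3R)-3-{(4R,5R)-5-[(2S)-4-(bromomethyl)-5-oxo-2,5-dihydrofuran-2-yl]-4-methyl-5-(triethylsilyloxy)pentyl}-3-methyloxirane-2-carbaldehyde | BrCC1=C[C@@H]([C@H](O[Si](CC)(CC)CC)[C@H](C)CCC[C@@]2(C)O[C@@H]2C=O)OC1=O | intermediate
16 | allylchromium dichloride formed from 15 (CrCl2 on C13, not isolated) | Cl[Cr](Cl)CC1=C[C@@H]([C@H](O[Si](CC)(CC)CC)[C@H](C)CCC[C@@]2(C)O[C@@H]2C=O)OC1=O | intermediate
17 | (4R,5R,6R,7R,8S,9R,10R)-4,5-epoxy-6-hydroxy-9-(triethylsilyloxy)germacr-11(13)-en-12,8-olide | C=C1C(=O)O[C@@H]2[C@H](O[Si](CC)(CC)CC)[C@H](C)CCC[C@@]3(C)O[C@@H]3[C@H](O)[C@@H]12 | intermediate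
18 | angelic acid, (2Z)-2-methylbut-2-enoic acid | C/C=C(/C)C(=O)O | starting material
19 | (4R,5R,6R,7R,8S,9R,10R)-6-angeloyloxy-4,5-epoxy-9-(triethylsilyloxy)germacr-11(13)-en-12,8-olide | C=C1C(=O)O[C@@H]2[C@H](O[Si](CC)(CC)CC)[C@H](C)CCC[C@@]3(C)O[C@@H]3[C@H](OC(=O)/C(C)=C\C)[C@@H]12 | intermediate
20 | CNP0165329.1, (4R,5R,6R,7S,8S,9R,10R)-6-angeloyloxy-4,5-epoxy-9-hydroxygermacr-11(13)-en-12,8-olide | C=C1C(=O)O[C@@H]2[C@H](O)[C@H](C)CCC[C@@]3(C)O[C@@H]3[C@H](OC(=O)/C(C)=C\C)[C@@H]12 | target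

## Step count and risks

Total: 13 steps. Longest linear sequence: 12 steps (steps 1, 2 and 4–13 from geranyl acetate); step 3 makes the allyl donor.

**Step 11 (ring closure).** The risks are oligomerisation, cis ring fusion or attack through C13 instead of C7, and translactonisation of the product to the 6,12-olide. Fallback, from 15 back to 17: replace the reductive metalation by a thermal allylboration. Borylation of 15 with B2pin2 and Pd2(dba)3 (cat.) in toluene gives the isolable pinacol allylboronate F1, whose ester-substituted allyl unit is too electron-poor to add to the aldehyde at room temperature. Heating F1 at high dilution (toluene, 90 °C) cyclises it through the same closed six-membered transition state without any reducing metal, and aqueous work-up of the borate gives 17.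

**Step 10 (metathesis).** The allylic bromide may alkylate or decompose the ruthenium alkylidene, and the 1,1-disubstituted electron-poor olefin is a slow partner. Fallback, from 12 back to 17 (bypassing 14 and 15): esterify 12 with 2-(acetoxymethyl)acrylic acid (DCC) to the 2-(acetoxymethyl)acrylate ester F2, which carries no halide. Ring-closing metathesis then gives the 3-(acetoxymethyl)butenolide F3. The ring is closed by the polarity-reversed route through zerovalent palladium: Pd(PPh3)4 (cat.) and Et2Zn at high dilution convert the π-allylpalladium acetate into an allylzinc that adds to the C6 aldehyde through the same chair, giving 17.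

**Step 4 (iridium allylation).** The catalyst must override the Felkin bias of the C10 methyl group, the benzoate may migrate from O8 to O9, and the transient α-chiral aldehyde may epimerise. Fallback, from 3 back to 10:
- Oxidise 3 to aldehyde 7 (Dess–Martin periodinane) and add CH2=CHMgBr at −78 °C to give the vinyl carbinol F4 as both C9 epimers.
- Sharpless kinetic resolution (Ti(OiPr)4, D-(−)-diisopropyl tartrate, t-BuOOH) epoxidises only the epimer with the required C9 configuration and gives the erythro epoxy alcohol F5.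
- Et3SiCl/imidazole gives its triethylsilyl ether F6, and K2CO3/MeOH removes the acetate to give the epoxy alcohol F7.
- Dimethylsulfonium methylide (Me3S+ I−, n-BuLi, THF, −10 °C) opens the terminal epoxide at CH2 and eliminates Me2S, giving the vinyl carbinol 10 with C8–OH free and C9–O already silylated.

## Further compounds

F1 | step 11 | (2S,3R)-3-methyl-3-{(4R,5R)-4-methyl-5-[(2S)-5-oxo-4-[(4,4,5,5-tetramethyl-1,3,2-dioxaborolan-2-yl)methyl]-2,5-dihydrofuran-2-yl]-5-(triethylsilyloxy)pentyl}oxirane-2-carbaldehyde | CC1(C)OB(CC2=C[C@@H]([C@H](O[Si](CC)(CC)CC)[C@H](C)CCC[C@@]3(C)O[C@@H]3C=O)OC2=O)OC1(C)C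
F2 | step 10 | (3S,4R,5R)-8-[(2R,3S)-3-formyl-2-methyloxiran-2-yl]-5-methyl-4-(triethylsilyloxy)oct-1-en-3-yl 2-(acetoxymethyl)prop-2-enoate | C=C(COC(C)=O)C(=O)O[C@@H](C=C)[C@H](O[Si](CC)(CC)CC)[C@H](C)CCC[C@@]1(C)O[C@@H]1C=O
F3 | step 10 | {(5S)-5-[(1R,2R)-5-[(2R,3S)-3-formyl-2-methyloxiran-2-yl]-2-methyl-1-(triethylsilyloxy)pentyl]-2-oxo-2,5-dihydrofuran-3-yl}methyl acetate | CC(=O)OCC1=C[C@@H]([C@H](O[Si](CC)(CC)CC)[C@H](C)CCC[C@@]2(C)O[C@@H]2C=O)OC1=O
F4 | step 4 | (2E,7R)-8-hydroxy-3,7-dimethyldeca-2,9-dien-1-yl acetate (both C8 epimers) | C=CC(O)[C@H](C)CCC/C(C)=C/COC(C)=O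
F5 | step 4 | (2E,7R,8R)-8-hydroxy-3,7-dimethyl-8-[(2S)-oxiran-2-yl]oct-2-en-1-yl acetate | C1O[C@@H]1[C@H](O)[C@H](C)CCC/C(C)=C/COC(C)=O
F6 | step 4 | (2E,7R,8R)-3,7-dimethyl-8-[(2S)-oxiran-2-yl]-8-(triethylsilyloxy)oct-2-en-1-yl acetate | C1O[C@@H]1[C@H](O[Si](CC)(CC)CC)[C@H](C)CCC/C(C)=C/COC(C)=O
F7 | step 4 | (2E,7R,8R)-3,7-dimethyl-8-[(2S)-oxiran-2-yl]-8-(triethylsilyloxy)oct-2-en-1-ol | C1O[C@@H]1[C@H](O[Si](CC)(CC)CC)[C@H](C)CCC/C(C)=C/CO
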